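The flask started with nothing dissolved.

| flask | solid substrate | partner | remark | time |
|---|---|---|---|---|
| north-east | 0.050 M | 0.95 equiv | the very flask that is asked about, followed so far |  |
| flask | 0.050 M | 0.950 equiv |  | 2.0 h |

north-east run (percent of the solid substrate charged)

| time / min | target / % | solid product / % |
|---|---|---|
| 2.00 | 2.5 | 0 |
| 5.00 | 6.2 | 0 |
| 10.0 | 12.3 | 1.3 |
| 15.0 | 20.2 | 0 |
| 20.0 | 26.1 | 0 |

(standard deviation of a reading: 1 percentage point)

- amounts and yields of target count solid product too
- given per volume of solution although it is solid: solid substrate, solid product
- on the list of suspects stand: target <-> isomer of the product; solid substrate <-> dissolved substrate; dissolved substrate + partner -> target; solid product <-> target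
- at the start none of the solid substrate is in solution
- dissolved substrate means what is dissolved; the solid is not counted in it

- how much target and solid product together there is at 2.0 h, in percent of the solid substrate charged
- concentration of dissolved substrate in solution at 2.0 h, in percent of saturation

In the first instants the solid substrate had to dissolve before it could meet the partner, yet target already read 2.5% at 2.00 min, and I saw no lag beyond the scatter of 1 percentage point. Solid product showed once, 1.3% at 10.0 min, so I merely kept an eye on it. By 20.0 min target stood at 26.1%, still on a nearly straight line, but I expected that line to bend as the partner, the limiting reagent at 0.950 equiv, was consumed.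

For the end I took the symmetric case as my zero: equal charges, the whole charge in solution, and a rate proportional to [dissolved substrate][partner]. In that case yield divided by what remains grows in proportion to time. The pace, that ratio divided by time, read from the last reading with its scatter, was 0.0177 /min. At 2.0 h this gave a ratio of 2.12, so I reckoned 67.9% of target and solid product together. The readings gave me no saturation value, so I put no figure on the second question.

The forecast gave 85% and 98%, holding that “the solution should be saturated or nearly so”; my yield lay below its figure.

The flask gave 68.3%, and its solution stood at 37.1% of saturation.

    target ⇌ isomer of the product (K = 1.67, k = 0.00121 /min)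
    solid substrate ⇌ dissolved substrate, rate k2*(cs2 - [dissolved substrate]) while solid is left; crystals form when [dissolved substrate] > cs2 (solubility = 37.0 mM, k = 0.528 /min)
    dissolved substrate + partner → target (k = 0.519 /M/min)
    solid product ⇌ target, rate k4*(cs4 - [target]) while solid is left; crystals form when [target] > cs4 (solubility = 17.0 mM, k = 3.29 /min)

Solid substrate was down to 0% by 1.00 h. Reckoned back from the result, this flask's pace over 2.0 h was 0.0180 /min, against 0.0177 /min from the early reading. For the neighbour flask at 0.085 M, with the same equivalents, the symmetric case scales the pace with concentration to 0.0300 /min and reckons 78.3%; that flask gave 76.5%.

The numbers in the tables were computed with constants of no real substance; scatter was added.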